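# Proposed total synthesis of CNP0185575.2 (31) through a rhodium-catalysed allene–diene [4+2] cycloaddition

Remark on the chemistry: atoms carry halimane numbers (ring A = C1–C5 and C10; ring B = C5–C10; C17 on C8; C18 = ester carbon and C19 = methyl on C4; C20 on C9; chain C11–C16), and the allene axis of 25 is (aR), which equals (M).

## The problem

- Target 31 is an octalin in which rings A and B share the C5–C10 bond and C10 is sp2 (C1=C10), so there is no ring-fusion relationship to lean on.
- Four ring stereocentres sit in two adjacent pairs. C4 is quaternary (methyl and methoxycarbonyl) next to C5–H. C8 carries a methyl next to the quaternary C9, which bears a methyl and the C11–C16 chain. The C8/C9 pair has to be related to C5 across ring B.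
- C9 carries two alkyl groups of similar size, so no reagent can tell its faces apart by bulk; its configuration must be handed over from a stereo-element that is already defined.
- C13 is too remote for any relay and is best bought with the chain.
- The (Z)-cinnamate isomerises, adds nucleophiles and is reduced easily, so it has to be made last.
- The C1=C10 alkene can slip to the tetrasubstituted C5=C10 position under acid or on palladium, which would erase C5.
- The hindered methyl ester must not meet unselective hydride reagents.
- The enabling feature is that C1=C10 is exocyclic to ring B and sits next to the quaternary C9. This is the pattern left when the distal bond C9=C10 of an allene C1=C10=C9 serves as the 2π partner for a diene C5=C6–C7=C8 held by the tether C4–C3–C2. One acyclic allene–diene, 25, can therefore give both rings and C5, C8 and C9, with the allene axis as the controller of C9.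

## Retrosynthesis

**Cinnamate (31 ⇐ 30 ⇐ 28 + 29).** The Z-alkene is traced to the alkyne of 30, and the C15–O ester bond is cut to alcohol 28 and phenylpropiolic acid 29. A Z-cinnamoyl unit cannot be carried through earlier steps, whereas an alkyne semi-reduction fixes the geometry in the last step. The forward reactions only have to leave the C1=C10 alkene alone.

**Ring B saturation and protecting group (28 ⇐ 27 ⇐ 26).** The C15 hydroxyl is masked as a silyl ether, and the C6–C7 single bond is traced to the C6=C7 alkene of 26. That alkene is the residue of a diene, which opens the way to a cycloaddition. The forward step must reduce the cis-disubstituted C6=C7 bond and spare the trisubstituted C1=C10 bond.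

**Key disconnection (26 ⇐ 25).** C5–C10 and C8–C9 are cut together. Both rings open, C5, C8 and C9 disappear, and what remains is the acyclic ester 25 with one ring-relevant stereocentre (C4), an E,E-diene and an allene axis.

- Compared with stepwise ring construction, this removes the need to build the C9 quaternary centre by enolate alkylation.
- The forward reaction must engage the distal allene bond and not the proximal one. Proximal addition would close a five-membered tether ring to a hydrindane.
- The forward reaction must also pick one diene face.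
- Plain heating was judged weak on both counts. The proximal bond is the less hindered one, and an unactivated pair needs temperatures at which hydrogen shifts set in.
- The step is therefore planned with monovalent rhodium, which is known to prefer the distal bond of tethered allenes and works near 50 °C.
- The allene axis fixes C9 outright, because ring A can only close on one face of the distal bond.
- The diene face is biased by two matched preferences: C20 rather than C11 under the diene, and the C4 ester rather than C19 in the pseudo-axial site of the forming ring A.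
- The methyl ester is kept as the C4 spectator because it is the flatter and smaller of the two C4 groups in an axial site.

**Allene (25 ⇐ 24 ⇐ 23).** The C9–C20 bond is cut, which turns the axis into a carbinol stereocentre at C1 of a propargylic alcohol. Anti-SN2′ delivery of methyl from copper is the standard way to translate a carbinol into a trisubstituted allene axis. The derivation of the stereochemical course shows that the (R) carbinol 23 gives the (aR) axis needed in 25.

**Fragment union (23 ⇐ 22 ⇐ 21 ⇐ 14 + 19).** The C1–C10 bond is cut to aldehyde 14 and terminal alkyne 19. Direct asymmetric alkynylation of an unbranched aldehyde was set aside in favour of addition, oxidation to ynone 22 and catalyst-controlled transfer hydrogenation. The C1 configuration decides C9, so it must be secure and independent of the remote centres C4 and C13.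

**Alkyne fragment (19 ⇐ 18 ⇐ 16 ⇐ 15).** The alkyne carbon C10 is removed to give aldehyde 18, and the C9 carbonyl is traced to the trisubstituted alkene of silyl-protected (R)-citronellol 16. Citronellol 15 supplies C13 with the right configuration and the C9–C16 carbons in three steps.

**Diene arm and C1 aldehyde (14 ⇐ 13 ⇐ 11 ⇐ 9 + 10 ⇐ 8).** The C1 aldehyde is traced to the terminal alkene of an allyl group. The C6–C7 bond is cut to vinyl iodide 9 and (E)-propenylboronic acid 10, and the C5=C6 bond to aldehyde 8. A one-step dienyl olefination of 8 would be shorter but would leave the C5=C6 geometry open. Iodo-olefination followed by a stereoretentive coupling defines both double bonds.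

**Quaternary C4 (8 ⇐ 7 ⇐ 6 ⇐ 4 ⇐ 1 + 2).** The aldehyde carbon C5 is the former carbinol carbon of a malate, and the C4–C19 and C4–C3 bonds are cut back to dimethyl (S)-malate 1 and allyl bromide 2.

- Enzymatic desymmetrisation of a 2-methyl-2-alkylmalonate was considered. Its selectivity is known to change size and sign with chain length, so it was not relied on.
- Two chelation-controlled alkylations of the malate dianion set C4 from a cheap chiral-pool carbinol with a predictable sense.
- That carbinol is then excised as the C5 aldehyde, which cannot epimerise.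

## Roads not taken

**Alternative 1:** This road cuts C8–C17 and C9–C11.

- Forward step: copper-catalysed asymmetric methyl addition to 2-methylcyclohex-2-en-1-one A1 and trapping of the enolate with the side-chain iodide A2 give the ring B ketone A3 in one pot. No ring is closed.
- Merits: the conjugate addition–alkylation sequence is established chemistry. It sets C8 by catalyst control and C9 trans to it by the usual anti alkylation, which is the relationship the target needs. In certainty per step it is better than the chosen plan.
- Weak points: A3 contains only ring B. Ring A, the C4 quaternary centre, C5 and the C1=C10 alkene all remain to be built on a ketone flanked by a quaternary carbon. Alkylation of a hindered enolate with an unactivated, β-unbranched iodide such as A2 is often inefficient.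
- Comparison: the chosen plan sets against this the closure of both rings and the creation of C5, C8 and C9 in one step. The price is one unproven reaction.

**Alternative 2:** This road cuts C2–C3 and C4–C5.

- Forward step: the ring B diene A4 (C2=C1–C10=C5), which would have to be made from A3, adds methacrolein A5 in an exo sense to give aldehyde A6 with the alkene already at C1=C10.
- Merits: Diels–Alder reactions of vinylcyclohexenes with α-substituted enals are ordinary chemistry. They have reliable regiochemistry and a real exo preference, and can be run with Lewis acid catalysis. This is an advantage over the chosen key step.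
- Weak points: the diene face must be chosen by the C9 quaternary centre, whose methyl and chain differ little. C4 and C5 would therefore be set relative to each other but not reliably relative to C8 and C9. A6 also needs oxidation and esterification, and the diene itself needs the whole of Alternative 1 first.
- Comparison: the chosen plan sets against this a C9 configuration that is dictated by the allene axis rather than by a small steric difference. It also has a shorter longest linear sequence.

**Alternative 3:** This road cuts C5–C6 and makes the C1–O bond in the reverse sense.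

- Forward step: the ring-A-fused 2-methylidenetetrahydropyran A7 (oxygen between C1 and C7) undergoes a Claisen rearrangement through a boat. C5–C6 forms, the alkene moves to C1=C10, and ring B closes as the C7 ketone A8.
- Merits: the rearrangement needs no catalyst and passes the C1 carbinol configuration to C5 suprafacially. The C7 ketone would allow C8 to be corrected by equilibration. In these respects it is at least as well founded as the chosen step.
- Weak points: A7 already contains C8 and the quaternary C9, which would have to be assembled by other means. The exocyclic enol ether has to be made from a hindered lactone. The C7 oxygen must be removed afterwards next to an epimerisable centre.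
- Comparison: the chosen plan sets against this a precursor without ring stereocentres other than C4, no deoxygenation, and fewer steps.

Key step: step 17

## Route

Step 1
Reactants: 1 dimethyl (S)-malate; 2 allyl bromide (3-bromoprop-1-ene)
Product: 4 dimethyl (2S,3R)-2-hydroxy-3-(prop-2-en-1-yl)butanedioate, via dilithium alkoxide enolate 3 (not isolated)
Conditions: LiN(SiMe3)2 (2.1 equiv), THF, −78 to −20 °C; then 2, −78 to −10 °C
Reagents that add atoms: none
Why: Fráter–Seebach alkylation: the chelated dianion 3 should be allylated on the face anti to the ester on the carbinol carbon, giving the (2S,3R) product. The new centre is re-enolised in step 2, so its purity is not critical.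

Step 2
Reactants: 4 dimethyl (2S,3R)-2-hydroxy-3-(prop-2-en-1-yl)butanedioate
Product: 6 dimethyl (2S,3S)-2-hydroxy-3-methyl-3-(prop-2-en-1-yl)butanedioate, via dilithium alkoxide enolate 5 (not isolated)
Conditions: LiN(i-Pr)2 (2.2 equiv), THF, −78 to −20 °C; then MeI, DMPU, −78 to 0 °C
Reagents that add atoms: iodomethane, CI
Why: Second Fráter–Seebach alkylation: in the chelated dianion 5 the methyl group should enter from the same face as the allyl group did in step 1, anti to the carbinol ester. The quaternary centre (future C4) is thereby set as (3S) by the malate carbinol alone.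

Step 3
Reactants: 6 dimethyl (2S,3S)-2-hydroxy-3-methyl-3-(prop-2-en-1-yl)butanedioate
Product: 7 methyl (2S)-2-[(1S)-1,2-dihydroxyethyl]-2-methylpent-4-enoate
Conditions: BH3·SMe2 (1.0 equiv), NaBH4 (5 mol %), THF, 0 °C to rt; MeOH quench
Reagents that add atoms: none
Why: Hydroxyl-directed borane reduction of an α-hydroxy ester: the alkoxyborane formed at the free hydroxyl should deliver hydride through a five-membered ring to the adjacent ester only. The neopentyl ester is not reached, and one equivalent of borane leaves no B–H for the terminal alkene.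

Step 4
Reactants: 7 methyl (2S)-2-[(1S)-1,2-dihydroxyethyl]-2-methylpent-4-enoate
Product: 8 methyl (2S)-2-formyl-2-methylpent-4-enoate
Conditions: NaIO4, THF/H2O, 0 °C to rt
Reagents that add atoms: none
Why: Periodate glycol cleavage removes the terminal carbon and unveils the C5 aldehyde. Its α-carbon is quaternary, so the aldehyde cannot enolise or epimerise.

Step 5
Reactants: 8 methyl (2S)-2-formyl-2-methylpent-4-enoate
Product: 9 methyl (2S)-2-[(E)-2-iodoethenyl]-2-methylpent-4-enoate
Conditions: CrCl2 (6 equiv), CHI3 (2 equiv), THF/1,4-dioxane, 0 °C to rt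
Reagents that add atoms: iodoform, IC(I)I
Why: Takai iodo-olefination: the geminal dichromium reagent should convert the hindered, non-enolisable aldehyde into the (E)-vinyl iodide. The ester and the terminal alkene are inert to it.

Step 6
Reactants: 9 methyl (2S)-2-[(E)-2-iodoethenyl]-2-methylpent-4-enoate; 10 (E)-prop-1-en-1-ylboronic acid
Product: 11 methyl (2S,3E,5E)-2-methyl-2-(prop-2-en-1-yl)hepta-3,5-dienoate
Conditions: Pd(PPh3)4 (5 mol %), K3PO4, THF/H2O, 45 °C
Reagents that add atoms: none
Why: Suzuki–Miyaura coupling proceeds with retention at both alkenyl carbons, so the E,E-diene follows from the two E partners. The mild temperature keeps the 1,5-diene from Cope rearrangement.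

Step 7
Reactants: 11 methyl (2S,3E,5E)-2-methyl-2-(prop-2-en-1-yl)hepta-3,5-dienoate
Product: 13 methyl (2S,3E,5E)-2-(3-hydroxypropyl)-2-methylhepta-3,5-dienoate, via B-alkyl-9-borabicyclononane 12 (not isolated)
Conditions: 9-BBN (1.1 equiv), THF, 0 °C to rt; then H2O2, aq. NaOH, 0 °C
Reagents that add atoms: hydrogen peroxide, OO
Why: Anti-Markovnikov hydroboration–oxidation: 9-BBN should add to the monosubstituted terminal alkene much faster than to the internal conjugated diene. Oxidation with retention gives the primary C1 alcohol.

Step 8
Reactants: 13 methyl (2S,3E,5E)-2-(3-hydroxypropyl)-2-methylhepta-3,5-dienoate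
Product: 14 methyl (2S,3E,5E)-2-methyl-2-(3-oxopropyl)hepta-3,5-dienoate
Conditions: Dess–Martin periodinane, NaHCO3, CH2Cl2, 0 °C to rt
Reagents that add atoms: none
Why: Dess–Martin oxidation of a primary alcohol under buffered, non-acidic conditions leaves the diene and the ester untouched.

Step 9
Reactants: 15 (R)-citronellol
Product: 16 tert-butyl{[(3R)-3,7-dimethyloct-6-en-1-yl]oxy}dimethylsilane
Conditions: TBSCl, imidazole, CH2Cl2, rt
Reagents that add atoms: tert-butyldimethylsilyl chloride, CC(C)(C)[Si](C)(C)Cl
Why: Standard silylation of a primary alcohol. The silyl ether survives organolithium, organocopper and rhodium steps and is removed by fluoride at the end.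

Step 10
Reactants: 16 tert-butyl{[(3R)-3,7-dimethyloct-6-en-1-yl]oxy}dimethylsilane
Product: 18 (4R)-6-{[tert-butyl(dimethyl)silyl]oxy}-4-methylhexanal, via secondary ozonide 17 (not isolated)
Conditions: O3, CH2Cl2, −78 °C; then PPh3, −78 °C to rt
Reagents that add atoms: ozone, [O-][O+]=O
Why: Ozonolysis with reductive work-up cleaves the only alkene to the C9 aldehyde. The C13 stereocentre is γ to the new carbonyl and is not at risk.

Step 11
Reactants: 18 (4R)-6-{[tert-butyl(dimethyl)silyl]oxy}-4-methylhexanal
Product: 19 tert-butyl(dimethyl){[(3R)-3-methylhept-6-yn-1-yl]oxy}silane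
Conditions: dimethyl (1-diazo-2-oxopropyl)phosphonate, K2CO3, MeOH, 0 °C to rt
Reagents that add atoms: dimethyl (1-diazo-2-oxopropyl)phosphonate, COP(=O)(OC)C(=[N+]=[N-])C(C)=O
Why: Ohira–Bestmann (Seyferth–Gilbert) homologation converts the aldehyde into the terminal alkyne under mild base and adds the carbon that becomes C10.

Step 12
Reactants: 19 tert-butyl(dimethyl){[(3R)-3-methylhept-6-yn-1-yl]oxy}silane; 14 methyl (2S,3E,5E)-2-methyl-2-(3-oxopropyl)hepta-3,5-dienoate
Product: 21 methyl (2S,3E,5E)-2-[(3RS,8R)-10-{[tert-butyl(dimethyl)silyl]oxy}-3-hydroxy-8-methyldec-4-yn-1-yl]-2-methylhepta-3,5-dienoate (both carbinol epimers), via lithium acetylide 20 (not isolated)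
Conditions: n-BuLi, THF, −78 °C; then 14, −78 °C; aq. NH4Cl
Reagents that add atoms: none
Why: 1,2-Addition of a lithium acetylide to an aldehyde at −78 °C should be much faster than attack on the neopentyl methyl ester. The carbinol forms without control, which steps 13 and 14 correct.

Step 13
Reactants: 21 methyl (2S,3E,5E)-2-[(3RS,8R)-10-{[tert-butyl(dimethyl)silyl]oxy}-3-hydroxy-8-methyldec-4-yn-1-yl]-2-methylhepta-3,5-dienoate
Product: 22 methyl (2S,3E,5E)-2-[(8R)-10-{[tert-butyl(dimethyl)silyl]oxy}-8-methyl-3-oxodec-4-yn-1-yl]-2-methylhepta-3,5-dienoate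
Conditions: Dess–Martin periodinane, NaHCO3, CH2Cl2, 0 °C
Reagents that add atoms: none
Why: Dess–Martin oxidation of a propargylic alcohol gives the ynone and erases the uncontrolled centre.

Step 14
Reactants: 22 methyl (2S,3E,5E)-2-[(8R)-10-{[tert-butyl(dimethyl)silyl]oxy}-8-methyl-3-oxodec-4-yn-1-yl]-2-methylhepta-3,5-dienoate
Product: 23 methyl (2S,3E,5E)-2-[(3R,8R)-10-{[tert-butyl(dimethyl)silyl]oxy}-3-hydroxy-8-methyldec-4-yn-1-yl]-2-methylhepta-3,5-dienoate
Conditions: RuCl(p-cymene)[(R,R)-TsDPEN] (2 mol %), i-PrOH, rt
Reagents that add atoms: none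
Why: Noyori asymmetric transfer hydrogenation of an alkynyl ketone: the catalyst alone decides the face. With the alkynyl group taking the role of the aryl group of an aryl ketone, the (R,R) ligand should give the (R) carbinol at C1 and leave alkyne and diene untouched.

Step 15
Reactants: 23 methyl (2S,3E,5E)-2-[(3R,8R)-10-{[tert-butyl(dimethyl)silyl]oxy}-3-hydroxy-8-methyldec-4-yn-1-yl]-2-methylhepta-3,5-dienoate
Product: 24 methyl (2S,3E,5E)-2-[(3R,8R)-10-{[tert-butyl(dimethyl)silyl]oxy}-3-(methanesulfonyloxy)-8-methyldec-4-yn-1-yl]-2-methylhepta-3,5-dienoate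
Conditions: MsCl, Et3N, CH2Cl2, −78 to −40 °C; used crude
Reagents that add atoms: methanesulfonyl chloride, CS(=O)(=O)Cl
Why: Sulfonylation at oxygen turns the carbinol into a leaving group without touching the stereocentre. The low temperature keeps the secondary propargylic mesylate intact.

Step 16
Reactants: 24 methyl (2S,3E,5E)-2-[(3R,8R)-10-{[tert-butyl(dimethyl)silyl]oxy}-3-(methanesulfonyloxy)-8-methyldec-4-yn-1-yl]-2-methylhepta-3,5-dienoate
Product: 25 methyl (2S,3E,5E)-2-[(8R)-10-{[tert-butyl(dimethyl)silyl]oxy}-5,8-dimethyldeca-3,4-dien-1-yl]-2-methylhepta-3,5-dienoate with (aR) allene axis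
Conditions: MeMgBr, CuBr·SMe2, LiBr, THF, −78 °C
Reagents that add atoms: methylmagnesium bromide, C[Mg]Br
Why: Organocopper anti-SN2′ substitution of a propargylic sulfonate: methyl should enter C9 on the face opposite to the departing mesylate, which translates the (R) carbinol into the (aR) axis. Grignard-derived methylcopper with LiBr at low temperature is used to limit racemisation and direct displacement.

Step 17
Reactants: 25 methyl (2S,3E,5E)-2-[(8R)-10-{[tert-butyl(dimethyl)silyl]oxy}-5,8-dimethyldeca-3,4-dien-1-yl]-2-methylhepta-3,5-dienoate with (aR) allene axis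
Product: 26 methyl (1S,5S,6R,8aS)-5-[(3R)-5-{[tert-butyl(dimethyl)silyl]oxy}-3-methylpentyl]-1,5,6-trimethyl-1,2,3,5,6,8a-hexahydronaphthalene-1-carboxylate
Conditions: [RhCl(cod)]2 (5 mol %), P(O-2-biphenylyl)3 (20 mol %), degassed THF (0.02 M), 45–60 °C
Reagents that add atoms: none
Why: Proposed new method: monovalent rhodium should bind the s-cis diene and the distal C9=C10 allene bond, join C5 to the central allene carbon C10 to give a rhodacycle held by the allyl units C6–C8 and C1–C10–C9, and close C8–C9 by reductive elimination, a net [4+2] that is suprafacial on both partners; the closest known reaction type is the intramolecular diene–allene [4+2] catalysed by zerovalent nickel or monovalent rhodium with triaryl phosphites, in which metal and ligand choose the allene bond, and what is new is a trisubstituted allene whose reacting terminus is fully substituted. Ring B closes as the six-membered cycloaddition ring (bonds C5–C10 and C8–C9), and ring A closes as the six-membered tether ring C4–C3–C2–C1=C10–C5, which keeps the untouched proximal bond as the C1=C10 alkene. C9 is set by the allene axis: ring A can only form with C5 cis to C2 across C1=C10, so C8 must reach C9 from the C2 side, where the (aR) axis has already placed C20 and C11. C5 and C8 are set relative to each other by the E,E geometry, which puts H5 and H8 on one face. Their sense relative to C9 and C4 depends on the diene face, and the favoured face should put the small C20 methyl under the diene (cis to C17) with the C4 ester pseudo-axial and turned away from the dienyl arm and C19 pseudo-equatorial; these two preferences were matched by choosing the (R) carbinol in 23. The step needs distal over proximal addition (the latter would give a hydrindane with an exocyclic alkene) and cycloaddition over hydride-shift isomerisation; rhodium with an electron-poor phosphite and the unhindered central carbon C10 are relied on for the first, mild temperature and dilution for the second.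

Step 18
Reactants: 26 methyl (1S,5S,6R,8aS)-5-[(3R)-5-{[tert-butyl(dimethyl)silyl]oxy}-3-methylpentyl]-1,5,6-trimethyl-1,2,3,5,6,8a-hexahydronaphthalene-1-carboxylate
Product: 27 methyl (1S,5S,6R,8aS)-5-[(3R)-5-{[tert-butyl(dimethyl)silyl]oxy}-3-methylpentyl]-1,5,6-trimethyl-1,2,3,5,6,7,8,8a-octahydronaphthalene-1-carboxylate
Conditions: 2-nitrobenzenesulfonylhydrazide, Et3N, CH2Cl2, rt (portions until 26 is consumed)
Reagents that add atoms: none
Why: Diimide reduction: the concerted syn transfer of two hydrogens should be much faster to the cis-disubstituted C6=C7 bond than to the trisubstituted C1=C10 bond. No metal is present that could move C1=C10 towards C5, and no stereocentre is formed.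

Step 19
Reactants: 27 methyl (1S,5S,6R,8aS)-5-[(3R)-5-{[tert-butyl(dimethyl)silyl]oxy}-3-methylpentyl]-1,5,6-trimethyl-1,2,3,5,6,7,8,8a-octahydronaphthalene-1-carboxylate
Product: 28 methyl (1S,5S,6R,8aS)-5-[(3R)-5-hydroxy-3-methylpentyl]-1,5,6-trimethyl-1,2,3,5,6,7,8,8a-octahydronaphthalene-1-carboxylate
Conditions: Bu4NF, THF, 0 °C to rt
Reagents that add atoms: none
Why: Fluoride cleavage of a primary silyl ether. The hindered methyl ester and the alkene are unaffected.

Step 20
Reactants: 28 methyl (1S,5S,6R,8aS)-5-[(3R)-5-hydroxy-3-methylpentyl]-1,5,6-trimethyl-1,2,3,5,6,7,8,8a-octahydronaphthalene-1-carboxylate; 29 phenylpropiolic acid (3-phenylprop-2-ynoic acid)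
Product: 30 methyl (1S,5S,6R,8aS)-1,5,6-trimethyl-5-{(3R)-3-methyl-5-[(3-phenylprop-2-ynoyl)oxy]pentyl}-1,2,3,5,6,7,8,8a-octahydronaphthalene-1-carboxylate
Conditions: DCC, DMAP (10 mol %), CH2Cl2, 0 °C
Reagents that add atoms: none
Why: Steglich esterification of a primary alcohol. Low temperature and a catalytic amount of DMAP limit conjugate addition to the arylpropiolate.

Step 21
Reactants: 30 methyl (1S,5S,6R,8aS)-1,5,6-trimethyl-5-{(3R)-3-methyl-5-[(3-phenylprop-2-ynoyl)oxy]pentyl}-1,2,3,5,6,7,8,8a-octahydronaphthalene-1-carboxylate
Product: 31 methyl (1S,5S,6R,8aS)-1,5,6-trimethyl-5-[(3R)-3-methyl-5-{[(2Z)-3-phenylprop-2-enoyl]oxy}pentyl]-1,2,3,5,6,7,8,8a-octahydronaphthalene-1-carboxylate (target)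
Conditions: H2 (1 atm), Pd/CaCO3 poisoned with Pb(OAc)2 (Lindlar catalyst), quinoline, EtOAc, rt; stopped after one equivalent
Reagents that add atoms: none
Why: Lindlar semi-hydrogenation: syn addition of one molecule of hydrogen to the alkyne should give the (Z)-cinnamate. The poisoned catalyst does not reduce or shift the hindered trisubstituted alkene.

## Compound list

1 | dimethyl (S)-malate | COC(=O)C[C@H](O)C(=O)OC | starting material
2 | allyl bromide | C=CCBr | starting material
3 | dilithium alkoxide enolate of 1 | COC(O[Li])=C[C@H](O[Li])C(=O)OC | intermediate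
4 | dimethyl (2S,3R)-2-hydroxy-3-(prop-2-en-1-yl)butanedioate | COC(=O)[C@H](CC=C)[C@H](O)C(=O)OC | intermediate
5 | dilithium alkoxide enolate of 4 | COC(O[Li])=C(CC=C)[C@H](O[Li])C(=O)OC | intermediate
6 | dimethyl (2S,3S)-2-hydroxy-3-methyl-3-(prop-2-en-1-yl)butanedioate | COC(=O)[C@@](C)(CC=C)[C@H](O)C(=O)OC | intermediate
7 | methyl (2S)-2-[(1S)-1,2-dihydroxyethyl]-2-methylpent-4-enoate | COC(=O)[C@@](C)(CC=C)[C@H](O)CO | intermediate
8 | methyl (2S)-2-formyl-2-methylpent-4-enoate | COC(=O)[C@@](C)(CC=C)C=O | intermediate
9 | methyl (2S)-2-[(E)-2-iodoethenyl]-2-methylpent-4-enoate | COC(=O)[C@@](C)(CC=C)/C=C/I | intermediate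
10 | (E)-prop-1-en-1-ylboronic acid | C/C=C/B(O)O | starting material
11 | methyl (2S,3E,5E)-2-methyl-2-(prop-2-en-1-yl)hepta-3,5-dienoate | COC(=O)[C@@](C)(CC=C)/C=C/C=C/C | intermediate
12 | B-alkyl-9-borabicyclononane from 11 (boron on the terminal carbon of the former allyl group) | COC(=O)[C@@](C)(CCCB1C2CCCC1CCC2)/C=C/C=C/C | intermediate
13 | methyl (2S,3E,5E)-2-(3-hydroxypropyl)-2-methylhepta-3,5-dienoate | COC(=O)[C@@](C)(CCCO)/C=C/C=C/C | intermediate
14 | methyl (2S,3E,5E)-2-methyl-2-(3-oxopropyl)hepta-3,5-dienoate | COC(=O)[C@@](C)(CCC=O)/C=C/C=C/C | intermediate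
15 | (R)-citronellol | CC(C)=CCC[C@@H](C)CCO | starting material
16 | tert-butyl{[(3R)-3,7-dimethyloct-6-en-1-yl]oxy}dimethylsilane | CC(C)=CCC[C@@H](C)CCO[Si](C)(C)C(C)(C)C | intermediate
17 | secondary ozonide (1,2,4-trioxolane) of 16 | CC1(C)OOC(CC[C@@H](C)CCO[Si](C)(C)C(C)(C)C)O1 | intermediate
18 | (4R)-6-{[tert-butyl(dimethyl)silyl]oxy}-4-methylhexanal | O=CCC[C@@H](C)CCO[Si](C)(C)C(C)(C)C | intermediate
19 | tert-butyl(dimethyl){[(3R)-3-methylhept-6-yn-1-yl]oxy}silane | C#CCC[C@@H](C)CCO[Si](C)(C)C(C)(C)C | intermediate
20 | lithium acetylide of 19 | [Li]C#CCC[C@@H](C)CCO[Si](C)(C)C(C)(C)C | intermediate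
21 | methyl (2S,3E,5E)-2-[(3RS,8R)-10-{[tert-butyl(dimethyl)silyl]oxy}-3-hydroxy-8-methyldec-4-yn-1-yl]-2-methylhepta-3,5-dienoate | COC(=O)[C@@](C)(CCC(O)C#CCC[C@@H](C)CCO[Si](C)(C)C(C)(C)C)/C=C/C=C/C | intermediate
22 | methyl (2S,3E,5E)-2-[(8R)-10-{[tert-butyl(dimethyl)silyl]oxy}-8-methyl-3-oxodec-4-yn-1-yl]-2-methylhepta-3,5-dienoate | COC(=O)[C@@](C)(CCC(=O)C#CCC[C@@H](C)CCO[Si](C)(C)C(C)(C)C)/C=C/C=C/C | intermediate
23 | methyl (2S,3E,5E)-2-[(3R,8R)-10-{[tert-butyl(dimethyl)silyl]oxy}-3-hydroxy-8-methyldec-4-yn-1-yl]-2-methylhepta-3,5-dienoate | COC(=O)[C@@](C)(CC[C@@H](O)C#CCC[C@@H](C)CCO[Si](C)(C)C(C)(C)C)/C=C/C=C/C | intermediate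
24 | methyl (2S,3E,5E)-2-[(3R,8R)-10-{[tert-butyl(dimethyl)silyl]oxy}-3-(methanesulfonyloxy)-8-methyldec-4-yn-1-yl]-2-methylhepta-3,5-dienoate | COC(=O)[C@@](C)(CC[C@@H](OS(C)(=O)=O)C#CCC[C@@H](C)CCO[Si](C)(C)C(C)(C)C)/C=C/C=C/C | intermediate
25 | methyl (2S,3E,5E)-2-[(8R)-10-{[tert-butyl(dimethyl)silyl]oxy}-5,8-dimethyldeca-3,4-dien-1-yl]-2-methylhepta-3,5-dienoate, allene axis (aR) | COC(=O)[C@@](C)(CCC([H])=[C@]=C(C)CC[C@@H](C)CCO[Si](C)(C)C(C)(C)C)/C=C/C=C/C | intermediate
26 | methyl (1S,5S,6R,8aS)-5-[(3R)-5-{[tert-butyl(dimethyl)silyl]oxy}-3-methylpentyl]-1,5,6-trimethyl-1,2,3,5,6,8a-hexahydronaphthalene-1-carboxylate | COC(=O)[C@@]1(C)CCC=C2[C@@H]1C=C[C@@H](C)[C@]2(C)CC[C@@H](C)CCO[Si](C)(C)C(C)(C)C | intermediate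
27 | methyl (1S,5S,6R,8aS)-5-[(3R)-5-{[tert-butyl(dimethyl)silyl]oxy}-3-methylpentyl]-1,5,6-trimethyl-1,2,3,5,6,7,8,8a-octahydronaphthalene-1-carboxylate | COC(=O)[C@@]1(C)CCC=C2[C@@H]1CC[C@@H](C)[C@]2(C)CC[C@@H](C)CCO[Si](C)(C)C(C)(C)C | intermediate
28 | methyl (1S,5S,6R,8aS)-5-[(3R)-5-hydroxy-3-methylpentyl]-1,5,6-trimethyl-1,2,3,5,6,7,8,8a-octahydronaphthalene-1-carboxylate | COC(=O)[C@@]1(C)CCC=C2[C@@H]1CC[C@@H](C)[C@]2(C)CC[C@@H](C)CCO | intermediate
29 | phenylpropiolic acid | OC(=O)C#Cc1ccccc1 | starting material
30 | methyl (1S,5S,6R,8aS)-1,5,6-trimethyl-5-{(3R)-3-methyl-5-[(3-phenylprop-2-ynoyl)oxy]pentyl}-1,2,3,5,6,7,8,8a-octahydronaphthalene-1-carboxylate | COC(=O)[C@@]1(C)CCC=C2[C@@H]1CC[C@@H](C)[C@]2(C)CC[C@@H](C)CCOC(=O)C#Cc1ccccc1 | intermediate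
31 | methyl (1S,5S,6R,8aS)-1,5,6-trimethyl-5-[(3R)-3-methyl-5-{[(2Z)-3-phenylprop-2-enoyl]oxy}pentyl]-1,2,3,5,6,7,8,8a-octahydronaphthalene-1-carboxylate | COC(=O)[C@@]1(C)CCC=C2[C@@H]1CC[C@@H](C)[C@]2(C)CC[C@@H](C)CCOC(=O)/C=C\c1ccccc1 | target

## Step count and least certain steps

Total step count: 21. Longest linear sequence: 18 (steps 1–8, then 12–21); the alkyne fragment takes 3 steps (9–11).

**Step 17 (key step, proposed new method).**

- Most likely failure: rhodium engages the proximal C1=C10 bond, which is less hindered and would close a five-membered tether ring to a hydrindane. The fully substituted C9 terminus slows both coupling and reductive elimination at the distal bond.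
- Other failures: rhodium hydride pathways may isomerise the allene to a 1,3-diene. Poor diene-face selection is also possible, because methyl and ester at C4 differ only modestly; it would give the C5,C8-bis-epimer.
- Fallback with known chemistry, setting out from alkyne 19 and aldehyde 14:
  - Zirconium-catalysed syn carboalumination of 19 (Me3Al, Cp2ZrCl2) and addition of the alkenylalane to 14 would give the (E)-allylic alcohol F1.
  - Dess–Martin oxidation would give the (E)-enone F2.
  - Intramolecular Diels–Alder reaction of this 1,7,9-decatrien-3-one under Me2AlCl forms the same bonds C5–C10 and C8–C9 and closes the same two rings, giving the cis-fused octalone F3. The E geometry holds C20 cis to the acyl carbon, so the usual carbonyl-endo transition state should place C20 cis to C17.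
  - Enol triflate formation toward the ring fusion under equilibrating conditions (Tf2O, 2,6-di-tert-butyl-4-methylpyridine) would give F4.
  - Reduction with Pd(OAc)2, PPh3, HCO2H and n-Bu3N removes the triflate and returns to the route at 26.
- Cost of the fallback: four extra steps, and the regiochemistry of enolisation toward C10 must be secured.

**Step 2.**

- Most likely failure: incomplete deprotonation of the hindered tertiary C–H beside the allyl group, or loss of facial discrimination with the small electrophile. Either leaves an inseparable error at C4.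
- Fallback, setting out from allyl bromide 2 and using it in the second alkylation instead of the first:
  - Dimethyl (R)-malate is methylated to dimethyl (2R,3S)-2-hydroxy-3-methylbutanedioate F5.
  - The dianion of F5 is allylated with 2 to the quaternary diester F6. The enolate is less hindered and the electrophile is larger and more reactive. The same C4 configuration results because both the order of electrophiles and the malate enantiomer are inverted.
  - Directed borane reduction gives the diol F7, and periodate cleavage returns to the route at 8.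

**Step 16.**

- Most likely failure: partial loss of the axial configuration through reversible electron transfer or addition–elimination by excess organocopper, or direct displacement at C1 to the branched alkyne.
- Fallback, setting out from mesylate 24: the transfer is moved from copper to palladium. Coupling with MeZnCl under Pd(PPh3)4 proceeds by anti oxidative addition to an allenylpalladium species and methyl transfer with retention. It should give the same allene 25, where the route is rejoined; no new compound is made (F0).

**Step 7.**

- Most likely failure: competing hydroboration of the conjugated diene once the terminal alkene is consumed, or double hydroboration.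
- Fallback, setting out from vinyl iodide 9: the order is changed so that no diene is present. The allyl group of 9 is hydroborated with 9-BBN and oxidised to the iodo alcohol F8. Suzuki coupling of F8 with 10 then gives 13, where the route is rejoined.

**Step 18.**

- Most likely failure: slow, incomplete reduction of the C6=C7 bond, which is branched at both allylic positions. Forcing the reaction would then erode selectivity against C1=C10.
- Fallback, setting out from 26: hydrogen is delivered by homogeneous catalysis with RhCl(PPh3)3 under H2 in benzene. This selects by alkene coordination and should stop at the disubstituted alkene. It returns at 27; no new compound is made (F0).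

## Further compounds

F1 | step 17 | methyl (2S,3E,5E)-2-[(4E,8R)-10-{[tert-butyl(dimethyl)silyl]oxy}-3-hydroxy-5,8-dimethyldec-4-en-1-yl]-2-methylhepta-3,5-dienoate (both carbinol epimers) | COC(=O)[C@@](C)(CCC(O)/C=C(\C)CC[C@@H](C)CCO[Si](C)(C)C(C)(C)C)/C=C/C=C/C
F2 | step 17 | methyl (2S,3E,5E)-2-[(4E,8R)-10-{[tert-butyl(dimethyl)silyl]oxy}-5,8-dimethyl-3-oxodec-4-en-1-yl]-2-methylhepta-3,5-dienoate | COC(=O)[C@@](C)(CCC(=O)/C=C(\C)CC[C@@H](C)CCO[Si](C)(C)C(C)(C)C)/C=C/C=C/C
F3 | step 17 | methyl (1S,4aS,5S,6R,8aS)-5-[(3R)-5-{[tert-butyl(dimethyl)silyl]oxy}-3-methylpentyl]-1,5,6-trimethyl-4-oxo-1,2,3,4,4a,5,6,8a-octahydronaphthalene-1-carboxylate | COC(=O)[C@@]1(C)CCC(=O)[C@H]2[C@@H]1C=C[C@@H](C)[C@]2(C)CC[C@@H](C)CCO[Si](C)(C)C(C)(C)C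
F4 | step 17 | methyl (1S,5S,6R,8aS)-5-[(3R)-5-{[tert-butyl(dimethyl)silyl]oxy}-3-methylpentyl]-1,5,6-trimethyl-4-{[(trifluoromethyl)sulfonyl]oxy}-1,2,3,5,6,8a-hexahydronaphthalene-1-carboxylate | COC(=O)[C@@]1(C)CCC(OS(=O)(=O)C(F)(F)F)=C2[C@@H]1C=C[C@@H](C)[C@]2(C)CC[C@@H](C)CCO[Si](C)(C)C(C)(C)C
F5 | step 2 | dimethyl (2R,3S)-2-hydroxy-3-methylbutanedioate | COC(=O)[C@@H](C)[C@@H](O)C(=O)OC
F6 | step 2 | dimethyl (2R,3S)-2-hydroxy-3-methyl-3-(prop-2-en-1-yl)butanedioate | COC(=O)[C@@](C)(CC=C)[C@@H](O)C(=O)OC
F7 | step 2 | methyl (2S)-2-[(1R)-1,2-dihydroxyethyl]-2-methylpent-4-enoate | COC(=O)[C@@](C)(CC=C)[C@@H](O)CO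
F0 | step 16 | none | none
F8 | step 7 | methyl (2S)-5-hydroxy-2-[(E)-2-iodoethenyl]-2-methylpentanoate | COC(=O)[C@@](C)(CCCO)/C=C/I
F0 | step 18 | none | none
A1 | alternative 1 | 2-methylcyclohex-2-en-1-one | CC1=CCCCC1=O
A2 | alternative 1 | tert-butyl{[(3S)-5-iodo-3-methylpentyl]oxy}dimethylsilane | ICC[C@@H](C)CCO[Si](C)(C)C(C)(C)C
A3 | alternative 1 | (2S,3R)-2-[(3R)-5-{[tert-butyl(dimethyl)silyl]oxy}-3-methylpentyl]-2,3-dimethylcyclohexan-1-one | O=C1CCC[C@@H](C)[C@]1(C)CC[C@@H](C)CCO[Si](C)(C)C(C)(C)C
A4 | alternative 2 | tert-butyl({(3R)-5-[(1S,6R)-2-ethenyl-1,6-dimethylcyclohex-2-en-1-yl]-3-methylpentyl}oxy)dimethylsilane | C=CC1=CCC[C@@H](C)[C@]1(C)CC[C@@H](C)CCO[Si](C)(C)C(C)(C)C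
A5 | alternative 2 | methacrolein | CC(=C)C=O
A6 | alternative 2 | (1S,5S,6R,8aS)-5-[(3R)-5-{[tert-butyl(dimethyl)silyl]oxy}-3-methylpentyl]-1,5,6-trimethyl-1,2,3,5,6,7,8,8a-octahydronaphthalene-1-carbaldehyde | O=C[C@@]1(C)CCC=C2[C@@H]1CC[C@@H](C)[C@]2(C)CC[C@@H](C)CCO[Si](C)(C)C(C)(C)C
A7 | alternative 3 | methyl (3S,4S,6S,8aS)-4-[(3R)-5-{[tert-butyl(dimethyl)silyl]oxy}-3-methylpentyl]-3,4,6-trimethyl-2-methylidene-3,4,6,7,8,8a-hexahydro-2H-chromene-6-carboxylate | COC(=O)[C@@]1(C)CC[C@@H]2OC(=C)[C@@H](C)[C@](C)(CC[C@@H](C)CCO[Si](C)(C)C(C)(C)C)C2=C1
A8 | alternative 3 | methyl (1S,5S,6S,8aS)-5-[(3R)-5-{[tert-butyl(dimethyl)silyl]oxy}-3-methylpentyl]-1,5,6-trimethyl-7-oxo-1,2,3,5,6,7,8,8a-octahydronaphthalene-1-carboxylate | COC(=O)[C@@]1(C)CCC=C2[C@@H]1CC(=O)[C@@H](C)[C@]2(C)CC[C@@H](C)CCO[Si](C)(C)C(C)(C)C
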